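**Plan**

- Retrosynthesis: the C5 styryl C=C bond is cut first (Horner–Wadsworth–Emmons), then the O1–C8a bond (Baeyer–Villiger ring expansion of a 1-indanone), then three bonds of ring A at once, C8a–C4a, C5–C6 and C7–C8 (alkyne [2+2+2]).
- Enabling feature: ring A of the chroman-2-one has hydrogen only on C6 and C8 and substituents on C4a, C5, C7 and C8a, so it is the sum of three alkynes C8a≡C8, C4a≡C5 and C6≡C7, the first two linked through C2–C3–C4.
- Forward: an open chain is built from O-benzylvanillin (Knoevenagel, conjugate alkynylation, decarboxylation, Weinreb amide, ethynyl ketone); one rhodium-catalysed step closes the cyclopentanone and benzene ring A together; oxygen insertion makes the lactone ring; the styryl arm is attached last.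
- Stereochemistry: the only stereocentre, C4 (R), is set by a copper-catalysed enantioselective conjugate addition of a terminal alkyne to an arylidene Meldrum's acid and is carried through unchanged; the (E)-alkene comes from the phosphonate olefination.
- Protecting groups: benzyl ethers on the three phenols and a tert-butyldiphenylsilyl ether on the future C5 carbon tolerate the acid-catalysed peracid step; a single BCl3 step frees the phenols.

Key step: step 8

Remark on the chemistry: the antipode of the PINAP ligand in step 2 is taken to be the one whose copper acetylide attacks the face of the arylidene Meldrum's acid that leads to the (R)-adduct; the sense of induction is to be confirmed on a small scale (chiral HPLC) before scale-up.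
Remark on the chemistry: the benzyl ynol ether of step 7 is kept as a cold solution and used the same day, because benzyl alkynyl ethers rearrange on warming.

**Step 1**
Reactants: 1 4-(benzyloxy)-3-methoxybenzaldehyde; 2 Meldrum's acid (2,2-dimethyl-1,3-dioxane-4,6-dione)
Product: 3 5-[4-(benzyloxy)-3-methoxybenzylidene]-2,2-dimethyl-1,3-dioxane-4,6-dione
Conditions: pyrrolidine (10 mol %), AcOH (10 mol %), toluene, rt
Reagents that add atoms: none
Why: Knoevenagel condensation of an aromatic aldehyde with the strongly C–H acidic Meldrum's acid under iminium catalysis is routine, the benzyl ether is inert and no stereocentre is formed.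

**Step 2**
Reactants: 3 5-[4-(benzyloxy)-3-methoxybenzylidene]-2,2-dimethyl-1,3-dioxane-4,6-dione; 4 tert-butyl(diphenyl)(prop-2-yn-1-yloxy)silane
Product: 5 5-{(1R)-1-[4-(benzyloxy)-3-methoxyphenyl]-4-[(tert-butyldiphenylsilyl)oxy]but-2-yn-1-yl}-2,2-dimethyl-1,3-dioxane-4,6-dione
Conditions: Cu(OAc)2·H2O (10 mol %), (R,Ra)-N-PINAP (10 mol %; antipode as fixed in the remark above), sodium L-ascorbate (20 mol %), 4 (3 equiv), H2O, 0 °C → rt
Reagents that add atoms: none
Why: This is the copper-catalysed enantioselective conjugate alkynylation of alkylidene Meldrum's acids in water, in which ascorbate generates monovalent copper and the P,N-ligated copper acetylide adds to the doubly activated acceptor with one face blocked by the ligand, so that the propargylic–benzylic carbon (C4 of the target) is formed R.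

**Step 3**
Reactants: 5 5-{(1R)-1-[4-(benzyloxy)-3-methoxyphenyl]-4-[(tert-butyldiphenylsilyl)oxy]but-2-yn-1-yl}-2,2-dimethyl-1,3-dioxane-4,6-dione
Product: 7 (3R)-3-[4-(benzyloxy)-3-methoxyphenyl]-6-[(tert-butyldiphenylsilyl)oxy]hex-4-ynoic acid, via substituted malonic acid 6 (not isolated)
Conditions: DMF/H2O (10:1), 100 °C
Reagents that add atoms: water, O
Why: Hydrolytic opening of the Meldrum's acid ring with loss of acetone followed by thermal decarboxylation of the malonic acid is standard, the silyl and benzyl ethers tolerate hot aqueous DMF, and the stereocentre is not enolisable.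

**Step 4**
Reactants: 7 (3R)-3-[4-(benzyloxy)-3-methoxyphenyl]-6-[(tert-butyldiphenylsilyl)oxy]hex-4-ynoic acid
Product: 9 (3R)-3-[4-(benzyloxy)-3-methoxyphenyl]-6-[(tert-butyldiphenylsilyl)oxy]-N-methoxy-N-methylhex-4-ynamide, via acyl imidazole 8 (not isolated)
Conditions: CDI, CH2Cl2, rt; then MeNHOMe·HCl, rt
Reagents that add atoms: N,O-dimethylhydroxylamine hydrochloride, CNOC.Cl
Why: Carbonyldiimidazole activation and aminolysis of the acyl imidazole give the Weinreb amide under near-neutral conditions that cannot touch the β-stereocentre.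

**Step 5**
Reactants: 9 (3R)-3-[4-(benzyloxy)-3-methoxyphenyl]-6-[(tert-butyldiphenylsilyl)oxy]-N-methoxy-N-methylhex-4-ynamide; 10 ethynylmagnesium bromide
Product: 12 (5R)-5-[4-(benzyloxy)-3-methoxyphenyl]-8-[(tert-butyldiphenylsilyl)oxy]octa-1,6-diyn-3-one, via bromomagnesium hemiaminal 11 (not isolated)
Conditions: 10 (0.5 M in THF, 3 equiv), THF, −78 → 0 °C; inverse quench into cold 1 M HCl
Reagents that add atoms: none
Why: In this Weinreb ketone synthesis the chelated tetrahedral magnesium adduct prevents over-addition, and the cold acidic inverse quench protonates the released N,O-dimethylhydroxylamine before it can add to the terminal ynone.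

**Step 6**
Reactants: 13 benzyl alcohol; 14 trichloroethylene
Product: 17 benzyl (E)-1,2-dichlorovinyl ether, via potassium benzyl oxide 15 (not isolated), via dichloroethyne 16 (not isolated)
Conditions: KH, THF, 0 °C; then 14, −50 °C → rt
Reagents that add atoms: none
Why: Alkoxide-induced dehydrochlorination of trichloroethylene and trans-addition of the alcohol across the transient dichloroalkyne is the established route to 1,2-dichlorovinyl ethers.

**Step 7**
Reactants: 17 benzyl (E)-1,2-dichlorovinyl ether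
Product: 20 (benzyloxy)ethyne, via benzyl chloroethynyl ether 18 (not isolated), via lithium benzyloxyacetylide 19 (not isolated)
Conditions: n-BuLi (2.2 equiv), THF, −78 °C; then H2O, −78 → 0 °C; pentane extraction, solvent exchanged to toluene in the cold
Reagents that add atoms: none
Why: The first equivalent of n-BuLi effects β-elimination of LiCl, the second chlorine–lithium exchange on the chloroalkyne, and low-temperature protonation of the lithium alkoxyacetylide gives the terminal ynol ether (known alkoxyacetylene synthesis).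

**Step 8**
Reactants: 12 (5R)-5-[4-(benzyloxy)-3-methoxyphenyl]-8-[(tert-butyldiphenylsilyl)oxy]octa-1,6-diyn-3-one; 20 (benzyloxy)ethyne
Product: 21 (3R)-6-(benzyloxy)-3-[4-(benzyloxy)-3-methoxyphenyl]-4-{[(tert-butyldiphenylsilyl)oxy]methyl}-2,3-dihydro-1H-inden-1-one
Conditions: RhCl(PPh3)3 (5 mol %), 20 (3 equiv), toluene, rt, slow addition of 12
Reagents that add atoms: none
Why: Oxidative cyclisation of the two tethered alkynes on monovalent rhodium gives a rhodacyclopentadiene fused to the nascent cyclopentenone (C2–C6 bond of 12, the C8a–C4a bond of the target), and insertion of 20 followed by reductive elimination forms the C5–C6 and C7–C8 bonds of the target. The closest known reaction type is the RhCl(PPh3)3-catalysed [2+2+2] cycloaddition of 1,6-diynes with terminal alkynes, which has been run with alkoxyalkynes and with ketone-tethered diynes. The five-membered ketone ring closes by metal-mediated oxidative coupling across the three-atom tether C3–C4–C5, and benzene ring A closes by formal [4+2] addition of the third alkyne to the metallacycle. No stereocentre is created, and the propargylic centre C5 of 12 is a spectator that the neutral catalyst should leave unchanged at room temperature. The step needs cross- over homo-cyclotrimerisation, which slow addition of the electron-poor diynone to an excess of the electron-rich ynol ether should secure. It also needs meta-regioselectivity (alkoxy-bearing carbon bonding to the unsubstituted terminus C1 of 12), which the bulky silyloxymethyl group on C7 should secure by forcing the unsubstituted end of the monoalkyne next to itself.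

**Step 9**
Reactants: 21 (3R)-6-(benzyloxy)-3-[4-(benzyloxy)-3-methoxyphenyl]-4-{[(tert-butyldiphenylsilyl)oxy]methyl}-2,3-dihydro-1H-inden-1-one
Product: 22 (4R)-7-(benzyloxy)-4-[4-(benzyloxy)-3-methoxyphenyl]-5-{[(tert-butyldiphenylsilyl)oxy]methyl}chroman-2-one
Conditions: mCPBA (2.5 equiv), TsOH·H2O (20 mol %), CH2Cl2, 0 °C → rt
Reagents that add atoms: mCPBA (3-chloroperoxybenzoic acid), O=C(OO)c1cccc(Cl)c1
Why: In this acid-catalysed Baeyer–Villiger oxidation the aryl carbon of the Criegee adduct migrates in preference to CH2, as established for 3-aryl-1-indanones giving 4-aryl-dihydrocoumarins; the benzyl and tert-butyldiphenylsilyl ethers are stable to the acid, no alkene is present yet and C4 is not involved.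

**Step 10**
Reactants: 22 (4R)-7-(benzyloxy)-4-[4-(benzyloxy)-3-methoxyphenyl]-5-{[(tert-butyldiphenylsilyl)oxy]methyl}chroman-2-one
Product: 23 (4R)-7-(benzyloxy)-4-[4-(benzyloxy)-3-methoxyphenyl]-5-(hydroxymethyl)chroman-2-one
Conditions: HF·pyridine, pyridine, THF, 0 °C → rt
Reagents that add atoms: none
Why: Fluoride-driven Si–O cleavage under mildly acidic, non-nucleophilic conditions leaves the aryl lactone and benzyl ethers intact, and the alcohol is oxidised without delay so that it cannot translactonise.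

**Step 11**
Reactants: 23 (4R)-7-(benzyloxy)-4-[4-(benzyloxy)-3-methoxyphenyl]-5-(hydroxymethyl)chroman-2-one
Product: 24 (4R)-7-(benzyloxy)-4-[4-(benzyloxy)-3-methoxyphenyl]-2-oxochromane-5-carbaldehyde
Conditions: Dess–Martin periodinane, CH2Cl2, 0 °C → rt
Reagents that add atoms: none
Why: Dess–Martin oxidation converts a benzylic alcohol into the aldehyde under neutral conditions without over-oxidation or attack on the lactone.

**Step 12**
Reactants: 25 [4-(benzyloxy)-3-methoxyphenyl]methanol
Product: 27 diethyl {[4-(benzyloxy)-3-methoxyphenyl]methyl}phosphonate, via benzylic chloride 26 (not isolated)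
Conditions: SOCl2, CH2Cl2, 0 °C → rt, evaporate; then P(OEt)3 (neat), 130 °C
Reagents that add atoms: triethyl phosphite, CCOP(OCC)OCC
Why: Chlorination of an electron-rich benzylic alcohol and Michaelis–Arbuzov reaction of the reactive chloride with triethyl phosphite is the standard entry to benzylphosphonates.

**Step 13**
Reactants: 24 (4R)-7-(benzyloxy)-4-[4-(benzyloxy)-3-methoxyphenyl]-2-oxochromane-5-carbaldehyde; 27 diethyl {[4-(benzyloxy)-3-methoxyphenyl]methyl}phosphonate
Product: 29 (4R)-7-(benzyloxy)-4-[4-(benzyloxy)-3-methoxyphenyl]-5-{(E)-2-[4-(benzyloxy)-3-methoxyphenyl]ethenyl}chroman-2-one, via potassium phosphonate carbanion 28 (not isolated)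
Conditions: 27 (1.2 equiv), KN(SiMe3)2 (1.1 equiv), THF, −78 °C; then 24, −78 → 0 °C
Reagents that add atoms: none
Why: Horner–Wadsworth–Emmons olefination of a benzylphosphonate carbanion with an aryl aldehyde gives the (E)-stilbene through the favoured trans-oxaphosphetane, and the preformed potassium carbanion, used without excess base at low temperature, should react at the aldehyde much faster than at the lactone.

**Step 14**
Reactants: 29 (4R)-7-(benzyloxy)-4-[4-(benzyloxy)-3-methoxyphenyl]-5-{(E)-2-[4-(benzyloxy)-3-methoxyphenyl]ethenyl}chroman-2-one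
Product: 30 CNP0277187.1, (4R)-7-hydroxy-4-(4-hydroxy-3-methoxyphenyl)-5-[(E)-2-(4-hydroxy-3-methoxyphenyl)ethenyl]chroman-2-one
Conditions: BCl3 (1 M in CH2Cl2, 6 equiv), pentamethylbenzene (9 equiv), CH2Cl2, −78 °C; then H2O
Reagents that add atoms: none
Why: BCl3 cleaves aryl benzyl ethers at −78 °C while pentamethylbenzene traps the benzyl cation (Lewis-acid debenzylation with a non-basic cation scavenger), conditions that spare aryl methyl ethers, the stilbene, the lactone and the C4 centre.

**Compound list**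

1 | 4-(benzyloxy)-3-methoxybenzaldehyde | COc1cc(C=O)ccc1OCc1ccccc1 | starting material
2 | Meldrum's acid (2,2-dimethyl-1,3-dioxane-4,6-dione) | CC1(C)OC(=O)CC(=O)O1 | starting material
3 | 5-[4-(benzyloxy)-3-methoxybenzylidene]-2,2-dimethyl-1,3-dioxane-4,6-dione | COc1cc(C=C2C(=O)OC(C)(C)OC2=O)ccc1OCc1ccccc1 | intermediate
4 | tert-butyl(diphenyl)(prop-2-yn-1-yloxy)silane | C#CCO[Si](c1ccccc1)(c1ccccc1)C(C)(C)C | starting material
5 | 5-{(1R)-1-[4-(benzyloxy)-3-methoxyphenyl]-4-[(tert-butyldiphenylsilyl)oxy]but-2-yn-1-yl}-2,2-dimethyl-1,3-dioxane-4,6-dione | CC(C)(C)[Si](c1ccccc1)(c1ccccc1)OCC#C[C@@H](c1ccc(OCc2ccccc2)c(OC)c1)C1C(=O)OC(C)(C)OC1=O | intermediate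
6 | {(1R)-1-[4-(benzyloxy)-3-methoxyphenyl]-4-[(tert-butyldiphenylsilyl)oxy]but-2-yn-1-yl}malonic acid | CC(C)(C)[Si](c1ccccc1)(c1ccccc1)OCC#C[C@@H](c1ccc(OCc2ccccc2)c(OC)c1)C(C(=O)O)C(=O)O | intermediate
7 | (3R)-3-[4-(benzyloxy)-3-methoxyphenyl]-6-[(tert-butyldiphenylsilyl)oxy]hex-4-ynoic acid | CC(C)(C)[Si](c1ccccc1)(c1ccccc1)OCC#C[C@@H](c1ccc(OCc2ccccc2)c(OC)c1)CC(=O)O | intermediate
8 | (3R)-3-[4-(benzyloxy)-3-methoxyphenyl]-6-[(tert-butyldiphenylsilyl)oxy]-1-(1H-imidazol-1-yl)hex-4-yn-1-one | CC(C)(C)[Si](c1ccccc1)(c1ccccc1)OCC#C[C@@H](c1ccc(OCc2ccccc2)c(OC)c1)CC(=O)n1ccnc1 | intermediate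
9 | (3R)-3-[4-(benzyloxy)-3-methoxyphenyl]-6-[(tert-butyldiphenylsilyl)oxy]-N-methoxy-N-methylhex-4-ynamide | CC(C)(C)[Si](c1ccccc1)(c1ccccc1)OCC#C[C@@H](c1ccc(OCc2ccccc2)c(OC)c1)CC(=O)N(C)OC | intermediate
10 | ethynylmagnesium bromide | C#C[Mg]Br | starting material
11 | bromomagnesium salt of (5R)-5-[4-(benzyloxy)-3-methoxyphenyl]-8-[(tert-butyldiphenylsilyl)oxy]-3-[methoxy(methyl)amino]octa-1,6-diyn-3-ol | CC(C)(C)[Si](c1ccccc1)(c1ccccc1)OCC#C[C@@H](c1ccc(OCc2ccccc2)c(OC)c1)CC(O[Mg]Br)(C#C)N(C)OC | intermediate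
12 | (5R)-5-[4-(benzyloxy)-3-methoxyphenyl]-8-[(tert-butyldiphenylsilyl)oxy]octa-1,6-diyn-3-one | CC(C)(C)[Si](c1ccccc1)(c1ccccc1)OCC#C[C@@H](c1ccc(OCc2ccccc2)c(OC)c1)CC(=O)C#C | intermediate
13 | benzyl alcohol | OCc1ccccc1 | starting material
14 | trichloroethylene | ClC=C(Cl)Cl | starting material
15 | potassium benzyl oxide | [K+].[O-]Cc1ccccc1 | intermediate
16 | dichloroethyne | ClC#CCl | intermediate
17 | benzyl (E)-1,2-dichlorovinyl ether | Cl/C=C(/Cl)OCc1ccccc1 | intermediate
18 | benzyl chloroethynyl ether | ClC#COCc1ccccc1 | intermediate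
19 | lithium benzyloxyacetylide | [Li]C#COCc1ccccc1 | intermediate
20 | (benzyloxy)ethyne | C#COCc1ccccc1 | intermediate
21 | (3R)-6-(benzyloxy)-3-[4-(benzyloxy)-3-methoxyphenyl]-4-{[(tert-butyldiphenylsilyl)oxy]methyl}-2,3-dihydro-1H-inden-1-one | CC(C)(C)[Si](c1ccccc1)(c1ccccc1)OCc1cc(OCc2ccccc2)cc2c1[C@@H](c1ccc(OCc3ccccc3)c(OC)c1)CC2=O | intermediate
22 | (4R)-7-(benzyloxy)-4-[4-(benzyloxy)-3-methoxyphenyl]-5-{[(tert-butyldiphenylsilyl)oxy]methyl}chroman-2-one | CC(C)(C)[Si](c1ccccc1)(c1ccccc1)OCc1cc(OCc2ccccc2)cc2c1[C@@H](c1ccc(OCc3ccccc3)c(OC)c1)CC(=O)O2 | intermediate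
23 | (4R)-7-(benzyloxy)-4-[4-(benzyloxy)-3-methoxyphenyl]-5-(hydroxymethyl)chroman-2-one | OCc1cc(OCc2ccccc2)cc2c1[C@@H](c1ccc(OCc3ccccc3)c(OC)c1)CC(=O)O2 | intermediate
24 | (4R)-7-(benzyloxy)-4-[4-(benzyloxy)-3-methoxyphenyl]-2-oxochromane-5-carbaldehyde | O=Cc1cc(OCc2ccccc2)cc2c1[C@@H](c1ccc(OCc3ccccc3)c(OC)c1)CC(=O)O2 | intermediate
25 | [4-(benzyloxy)-3-methoxyphenyl]methanol | COc1cc(CO)ccc1OCc1ccccc1 | starting material
26 | 1-(benzyloxy)-4-(chloromethyl)-2-methoxybenzene | COc1cc(CCl)ccc1OCc1ccccc1 | intermediate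
27 | diethyl {[4-(benzyloxy)-3-methoxyphenyl]methyl}phosphonate | CCOP(=O)(Cc1ccc(OCc2ccccc2)c(OC)c1)OCC | intermediate
28 | potassium salt of the benzylic carbanion of 27 | CCOP(=O)([CH-]c1ccc(OCc2ccccc2)c(OC)c1)OCC.[K+] | intermediate
29 | (4R)-7-(benzyloxy)-4-[4-(benzyloxy)-3-methoxyphenyl]-5-{(E)-2-[4-(benzyloxy)-3-methoxyphenyl]ethenyl}chroman-2-one | COc1cc(/C=C/c2cc(OCc3ccccc3)cc3c2[C@@H](c2ccc(OCc4ccccc4)c(OC)c2)CC(=O)O3)ccc1OCc1ccccc1 | intermediate
30 | CNP0277187.1, (4R)-7-hydroxy-4-(4-hydroxy-3-methoxyphenyl)-5-[(E)-2-(4-hydroxy-3-methoxyphenyl)ethenyl]chroman-2-one | COc1cc(/C=C/c2cc(O)cc3c2[C@@H](c2ccc(O)c(OC)c2)CC(=O)O3)ccc1O | target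

**Step count**

Total: 14 steps. Longest linear sequence: 11 steps (steps 1–5, 8–11, 13 and 14).

**Steps most likely to fail**

Step 8. The diynone may cyclotrimerise or oligomerise with itself, the ynol ether may decompose at the metal, or the monoalkyne may insert in the opposite sense and place the oxygen next to the silyloxymethyl group. The fallback sets out from 12 and introduces the C7 oxygen after ring construction instead of carrying it on the alkyne. Cycloaddition of 12 with commercial 2-ethynyl-4,4,5,5-tetramethyl-1,3,2-dioxaborolane under Cp*RuCl(cod) in 1,2-dichloroethane at rt, a known partner class with a strong meta preference, should give the arylboronate (3R)-3-[4-(benzyloxy)-3-methoxyphenyl]-4-{[(tert-butyldiphenylsilyl)oxy]methyl}-6-(4,4,5,5-tetramethyl-1,3,2-dioxaborolan-2-yl)-2,3-dihydro-1H-inden-1-one F1. Oxidation of the C–B bond with NaBO3·4H2O in THF/H2O should give the phenol (3R)-3-[4-(benzyloxy)-3-methoxyphenyl]-4-{[(tert-butyldiphenylsilyl)oxy]methyl}-6-hydroxy-2,3-dihydro-1H-inden-1-one F2. Benzylation (BnBr, K2CO3, DMF) brings the material back to the route at 21.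

Step 2. The copper acetylide of an aliphatic alkyne may turn over slowly on this electron-rich arylidene, or the ligand may discriminate the two faces poorly. The fallback sets out from 3 and replaces asymmetric catalysis by resolution. Alkyne 4 is metallated with EtMgBr in THF to {3-[(tert-butyldiphenylsilyl)oxy]prop-1-yn-1-yl}magnesium bromide F3, which should add 1,4 to 3 to give the racemic adduct 5-{1-[4-(benzyloxy)-3-methoxyphenyl]-4-[(tert-butyldiphenylsilyl)oxy]but-2-yn-1-yl}-2,2-dimethyl-1,3-dioxane-4,6-dione F4. Heating in DMF/H2O should lead through the racemic malonic acid F5 (not isolated) to racemic 3-[4-(benzyloxy)-3-methoxyphenyl]-6-[(tert-butyldiphenylsilyl)oxy]hex-4-ynoic acid F6. Crystallisation with cis-1-amino-2-indanol (the enantiomer that gives the less soluble salt of the (R)-acid) should give the cis-1-amino-2-indanol salt of the (R)-acid F7. Acidification with aqueous KHSO4 releases 7, where the route is rejoined.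

Step 13. The carbanion, or the alkoxide formed on its addition to the aldehyde, may open or translactonise the aryl lactone in competition with olefination. The fallback sets out from 24 and avoids basic carbanions altogether. Takai olefination (CHI3, CrCl2, THF, 0 °C) should give the vinyl iodide (4R)-7-(benzyloxy)-4-[4-(benzyloxy)-3-methoxyphenyl]-5-[(E)-2-iodoethenyl]chroman-2-one F8. Suzuki–Miyaura coupling with commercial [4-(benzyloxy)-3-methoxyphenyl]boronic acid (Pd(PPh3)4, CsF, dioxane, 80 °C, anhydrous) should proceed with retention of the alkene geometry and comes back to the route at 29.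

**Further compounds**

F1 | step 8 | (3R)-3-[4-(benzyloxy)-3-methoxyphenyl]-4-{[(tert-butyldiphenylsilyl)oxy]methyl}-6-(4,4,5,5-tetramethyl-1,3,2-dioxaborolan-2-yl)-2,3-dihydro-1H-inden-1-one | CC(C)(C)[Si](c1ccccc1)(c1ccccc1)OCc1cc(B2OC(C)(C)C(C)(C)O2)cc2c1[C@@H](c1ccc(OCc3ccccc3)c(OC)c1)CC2=O
F2 | step 8 | (3R)-3-[4-(benzyloxy)-3-methoxyphenyl]-4-{[(tert-butyldiphenylsilyl)oxy]methyl}-6-hydroxy-2,3-dihydro-1H-inden-1-one | CC(C)(C)[Si](c1ccccc1)(c1ccccc1)OCc1cc(O)cc2c1[C@@H](c1ccc(OCc3ccccc3)c(OC)c1)CC2=O
F3 | step 2 | {3-[(tert-butyldiphenylsilyl)oxy]prop-1-yn-1-yl}magnesium bromide | Br[Mg]C#CCO[Si](c1ccccc1)(c1ccccc1)C(C)(C)C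
F4 | step 2 | racemic 5-{1-[4-(benzyloxy)-3-methoxyphenyl]-4-[(tert-butyldiphenylsilyl)oxy]but-2-yn-1-yl}-2,2-dimethyl-1,3-dioxane-4,6-dione | CC(C)(C)[Si](c1ccccc1)(c1ccccc1)OCC#CC(c1ccc(OCc2ccccc2)c(OC)c1)C1C(=O)OC(C)(C)OC1=O
F5 | step 2 | racemic {1-[4-(benzyloxy)-3-methoxyphenyl]-4-[(tert-butyldiphenylsilyl)oxy]but-2-yn-1-yl}malonic acid | CC(C)(C)[Si](c1ccccc1)(c1ccccc1)OCC#CC(c1ccc(OCc2ccccc2)c(OC)c1)C(C(=O)O)C(=O)O
F6 | step 2 | racemic 3-[4-(benzyloxy)-3-methoxyphenyl]-6-[(tert-butyldiphenylsilyl)oxy]hex-4-ynoic acid | CC(C)(C)[Si](c1ccccc1)(c1ccccc1)OCC#CC(c1ccc(OCc2ccccc2)c(OC)c1)CC(=O)O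
F7 | step 2 | cis-1-amino-2-indanol salt of (3R)-3-[4-(benzyloxy)-3-methoxyphenyl]-6-[(tert-butyldiphenylsilyl)oxy]hex-4-ynoic acid (one antipode of the amine, its configuration not encoded in the SMILES) | CC(C)(C)[Si](c1ccccc1)(c1ccccc1)OCC#C[C@@H](c1ccc(OCc2ccccc2)c(OC)c1)CC(=O)[O-].[NH3+]C1C(O)Cc2ccccc21
F8 | step 13 | (4R)-7-(benzyloxy)-4-[4-(benzyloxy)-3-methoxyphenyl]-5-[(E)-2-iodoethenyl]chroman-2-one | I/C=C/c1cc(OCc2ccccc2)cc2c1[C@@H](c1ccc(OCc3ccccc3)c(OC)c1)CC(=O)O2
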